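One question stands for this flask, and it concerns a rate at a fixed conversion rather than at a fixed time.

    starting material + fresh carrier → target + spent carrier (k1 = 0.338 M⁻¹ s⁻¹)
    spent carrier + salt in the second phase ⇌ fresh carrier + spent salt in the second phase (K2 = 0.0999, k2 = 1.98 M⁻¹ s⁻¹)
    starting material + spent carrier → spent catalyst (k3 = 0.0224 M⁻¹ s⁻¹)
    starting material + protic impurity → quenched substrate (k4 = 0.314 M⁻¹ s⁻¹)
starting material 0.20 M; salt in the second phase 0.400 M; protic impurity 4.00 mM; spent carrier 5.0 mM; volume of the second phase over the first 0.50
- in the second phase: salt in the second phase, spent salt in the second phase; everything else is in the first
- charges count per volume of the first phase; a concentration in a rate is the amount of a species over the volume of its own phase; every rate counts per litre of the first phase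
- charge of starting material (flask): 0.20 M
1. apparent order in salt in the second phase when 20% of the starting material are converted (percent change of the rate of making target for one percent more salt in the second phase charged)

Two chemists dispute the answer. The first argues from rates: with the salt as charged, spent carrier turns over at 95 min⁻¹ in the transfer step and fresh carrier at 4.1 min⁻¹ in the productive step, so transfer is the faster by far. In this view the carrier stays fresh, and the order in salt lies near 0.

The second, whose reckoning this is, accepts the same comparison and concludes differently. A step that fast may be taken as a pre-equilibrium, and the question is where that equilibrium lies. Salt and spent salt share a phase, so their volume cancels. Let w be the fraction of the salt charge turned to spent salt. I count the converted starting material less the protic impurity charge, which consumes substrate without salt, and get w = 9.00% at the asked conversion. The balance number, the equilibrium constant times the salt left over the spent salt, is then 1.01. The fresh share of the living carrier is the balance number over one plus itself, 0.503. At fixed conversion, more salt raises that share with an order of 0.547.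

The balance number also enters the carrier's losses. Spent catalyst forms per target at the ratio of the two rate constants divided by the balance number, and this ratio climbs as w grows. Summed up to the asked conversion, with salt at its mean, the loss is 22.5% of the carrier charge. More salt shrinks that loss, which adds 0.304. My order is therefore 0.851.

The forecast takes the second side with 0.83, a little lower than my figure, on the grounds of “the carrier split about evenly between fresh and spent”.

The simulation gives 0.86 at the asked conversion, which is reached at 3.51 min with target made at 0.00582 M min⁻¹; the forecast stands within its tolerance, and the first chemist's order near 0 does not stand. In this flask, salt left at 95.2% after 1.20 min gives a balance number of 1.97, and salt left at 85.1% after 12.0 min gives 0.570. The first view lies nearer this flask at the earlier time, while the balance number is higher, with fresh carrier at 59.8% and spent carrier at 32.6%. At 12.0 min, the later balance number gives a fresh share of the living carrier of 0.363, and this flask holds fresh carrier at 9.93% against spent carrier at 17.7%.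

Its constants belong to no real substance; what happens was integrated by code.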